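**Strategy.** The target is cut between C2 and the C3 carbonyl carbon. C3 lies exactly two carbons from guaiacyl ring A, so C2 is the terminal carbon of a ring-A styrene and C1 its benzylic position. The key step is a photocatalytic, phosphine-mediated deoxygenative hydroacylation: the free (R)-β-hydroxy acid carrying C3–C7 and ring B gives a nucleophilic C3 acyl radical that adds to C2 of 4-benzyloxy-3-methoxystyrene, ring A stabilising the C1 radical. One operation joins both halves at the ketone oxidation level without activating either partner or protecting the C5 hydroxyl. The C5 stereocenter comes from a Noyori hydrogenation; one hydrogenolysis ends the route.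

Key step: step 6

Remark on configuration: the only stereocenter is C5 of the heptan-3-one chain; with priorities OH > C4 > C6 > H the given SMILES is (5R).
Remark on materials: 1-(benzyloxy)-2-methoxy-4-vinylbenzene is taken as a catalogue compound (it is otherwise one Wittig methylenation away from O-benzylvanillin).
Abbreviations: dFMeppy = cyclometalated 2-(2,4-difluorophenyl)-5-methylpyridine; dtbbpy = 4,4'-di-tert-butyl-2,2'-bipyridine; CDI = 1,1'-carbonyldiimidazole.

**Step 1**
Reactants: 1 3,4-dihydroxy-5-methoxybenzaldehyde (5-hydroxyvanillin); 2 benzyl bromide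
Product: 3 3,4-bis(benzyloxy)-5-methoxybenzaldehyde
Conditions: BnBr (2.4 equiv), K2CO3 (3 equiv), DMF, 60 °C
Reagents that add atoms: benzyl bromide (2), BrCc1ccccc1
Why: Williamson ether synthesis, in which both phenoxides are alkylated by the primary benzylic bromide while the aldehyde is inert to K2CO3.

**Step 2**
Reactants: 3 3,4-bis(benzyloxy)-5-methoxybenzaldehyde; 4 Meldrum's acid (2,2-dimethyl-1,3-dioxane-4,6-dione)
Product: 7 3-[3,4-bis(benzyloxy)-5-methoxyphenyl]propanoic acid, via arylidene Meldrum's acid 5 (not isolated), via benzyl Meldrum's acid 6 (not isolated)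
Conditions: Meldrum's acid (1.1 equiv), HCO2H/Et3N (5:2), 95–100 °C; aqueous HCl work-up
Reagents that add atoms: Meldrum's acid (4), CC1(C)OC(=O)CC(=O)O1; water, O
Why: Tandem Knoevenagel condensation, conjugate transfer reduction of the strongly electrophilic alkylidene Meldrum's acid by formate, and thermal loss of acetone and CO2 with capture by water; the aryl benzyl ethers should survive because no hydrogenolysis metal is present.

**Step 3**
Reactants: 7 3-[3,4-bis(benzyloxy)-5-methoxyphenyl]propanoic acid; 8 potassium methyl malonate
Product: 11 methyl 5-[3,4-bis(benzyloxy)-5-methoxyphenyl]-3-oxopentanoate, via acyl imidazolide 9 (not isolated), via acylmalonic half ester 10 (not isolated)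
Conditions: CDI (1.2 equiv), THF, rt; then potassium methyl malonate (2 equiv), MgCl2 (1.5 equiv), Et3N, THF, rt to 50 °C; 1 M HCl work-up
Reagents that add atoms: potassium methyl malonate (8), COC(=O)CC(=O)[O-].[K+]
Why: Masamune–Brooks homologation, in which the magnesium enolate of the malonate half ester is C-acylated by the imidazolide and the adduct decarboxylates to the β-keto ester.

**Step 4**
Reactants: 11 methyl 5-[3,4-bis(benzyloxy)-5-methoxyphenyl]-3-oxopentanoate
Product: 12 methyl (3R)-5-[3,4-bis(benzyloxy)-5-methoxyphenyl]-3-hydroxypentanoate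
Conditions: RuCl2[(R)-BINAP] (0.5 mol %), H2 (20 atm), MeOH/CH2Cl2 (4:1), 50 °C
Reagents that add atoms: none
Why: Noyori asymmetric hydrogenation of a β-keto ester, in which the ester carbonyl chelates ruthenium and (R)-BINAP directs hydride to the ketone face that gives the (3R)-carbinol (the sense in which methyl acetoacetate gives methyl (R)-3-hydroxybutanoate); the homogeneous ruthenium catalyst should not cleave aryl benzyl ethers.

**Step 5**
Reactants: 12 methyl (3R)-5-[3,4-bis(benzyloxy)-5-methoxyphenyl]-3-hydroxypentanoate
Product: 13 (3R)-5-[3,4-bis(benzyloxy)-5-methoxyphenyl]-3-hydroxypentanoic acid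
Conditions: LiOH·H2O (2 equiv), THF/H2O (3:1), 0 °C to rt; then 1 M HCl to pH 3
Reagents that add atoms: lithium hydroxide, [Li+].[OH-]
Why: Ester saponification by acyl–oxygen cleavage leaves the carbinol C–O bond untouched, so the (3R) configuration is kept, and the low temperature suppresses β-elimination.

**Step 6**
Reactants: 13 (3R)-5-[3,4-bis(benzyloxy)-5-methoxyphenyl]-3-hydroxypentanoic acid; 14 1-(benzyloxy)-2-methoxy-4-vinylbenzene (4-benzyloxy-3-methoxystyrene)
Product: 15 (5R)-7-[3,4-bis(benzyloxy)-5-methoxyphenyl]-1-[4-(benzyloxy)-3-methoxyphenyl]-5-hydroxyheptan-3-one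
Conditions: 14 (2 equiv), [Ir(dFMeppy)2(dtbbpy)]PF6 (2 mol %), PMe2Ph (1.5 equiv), 2,6-lutidine (1 equiv), degassed MeCN, blue LEDs (450 nm), rt
Reagents that add atoms: none
Why: The photoexcited iridium complex (trivalent iridium) oxidises PMe2Ph to its radical cation, the lutidinium carboxylate of 13 adds to phosphorus, and β-scission of the acyloxyphosphoranyl radical expels dimethylphenylphosphine oxide and leaves the C3 acyl radical. This nucleophilic σ-radical adds to the unsubstituted terminus of styrene 14, forming the C2–C3 bond and a C1 benzylic radical delocalised into ring A; reduction by the divalent iridium state and protonation by lutidinium complete an anti-Markovnikov hydroacylation and close the catalytic cycle. The closest known reaction type is the photoredox, phosphine-mediated deoxygenative hydroacylation of styrenes with aliphatic carboxylic acids, which gives dialkyl ketones of exactly this ArCH2CH2C(=O)R pattern. No ring is closed and no stereocenter is formed; C5 is a non-acidic carbinol carbon two atoms from the radical site and should keep its (R) configuration. The step needs regioselectivity, secured by the benzylic stabilisation that only terminal attack provides, and chemoselectivity for the carboxylate over the free C5 hydroxyl, expected because the anionic carboxylate captures the phosphine radical cation much faster than a neutral secondary alcohol and an alkoxyphosphoranyl radical of an unactivated alcohol fragments only slowly. A primary acyl radical loses CO slowly, and the mildly oxidising photocatalyst with excess phosphine should keep direct oxidation of the electron-rich styrene in the background.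

**Step 7**
Reactants: 15 (5R)-7-[3,4-bis(benzyloxy)-5-methoxyphenyl]-1-[4-(benzyloxy)-3-methoxyphenyl]-5-hydroxyheptan-3-one
Product: 16 (5R)-7-(3,4-dihydroxy-5-methoxyphenyl)-5-hydroxy-1-(4-hydroxy-3-methoxyphenyl)heptan-3-one
Conditions: H2 (1 atm), 10% Pd/C, EtOAc/MeOH (1:1), rt; filtration and concentration under argon
Reagents that add atoms: none
Why: Hydrogenolysis of the three aryl benzyl ethers on palladium under neutral conditions, to which the dialkyl ketone, the non-benzylic secondary alcohol and the C5 stereocenter are inert and which avoid acid- or base-induced dehydration of the β-hydroxy ketone.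

**Compound list**

1 | 3,4-dihydroxy-5-methoxybenzaldehyde (5-hydroxyvanillin) | O=Cc1cc(O)c(O)c(OC)c1 | starting material
2 | benzyl bromide | BrCc1ccccc1 | starting material
3 | 3,4-bis(benzyloxy)-5-methoxybenzaldehyde | O=Cc1cc(OCc2ccccc2)c(OCc2ccccc2)c(OC)c1 | intermediate
4 | Meldrum's acid (2,2-dimethyl-1,3-dioxane-4,6-dione) | CC1(C)OC(=O)CC(=O)O1 | starting material
5 | 5-[3,4-bis(benzyloxy)-5-methoxybenzylidene]-2,2-dimethyl-1,3-dioxane-4,6-dione | CC1(C)OC(=O)C(=Cc2cc(OCc3ccccc3)c(OCc3ccccc3)c(OC)c2)C(=O)O1 | intermediate
6 | 5-[3,4-bis(benzyloxy)-5-methoxybenzyl]-2,2-dimethyl-1,3-dioxane-4,6-dione | CC1(C)OC(=O)C(Cc2cc(OCc3ccccc3)c(OCc3ccccc3)c(OC)c2)C(=O)O1 | intermediate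
7 | 3-[3,4-bis(benzyloxy)-5-methoxyphenyl]propanoic acid | OC(=O)CCc1cc(OCc2ccccc2)c(OCc2ccccc2)c(OC)c1 | intermediate
8 | potassium methyl malonate | COC(=O)CC(=O)[O-].[K+] | starting material
9 | 3-[3,4-bis(benzyloxy)-5-methoxyphenyl]-1-(imidazol-1-yl)propan-1-one | O=C(CCc1cc(OCc2ccccc2)c(OCc2ccccc2)c(OC)c1)n1ccnc1 | intermediate
10 | 2-(methoxycarbonyl)-5-[3,4-bis(benzyloxy)-5-methoxyphenyl]-3-oxopentanoic acid (present as its magnesium salt) | COC(=O)C(C(=O)O)C(=O)CCc1cc(OCc2ccccc2)c(OCc2ccccc2)c(OC)c1 | intermediate
11 | methyl 5-[3,4-bis(benzyloxy)-5-methoxyphenyl]-3-oxopentanoate | COC(=O)CC(=O)CCc1cc(OCc2ccccc2)c(OCc2ccccc2)c(OC)c1 | intermediate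
12 | methyl (3R)-5-[3,4-bis(benzyloxy)-5-methoxyphenyl]-3-hydroxypentanoate | COC(=O)C[C@H](O)CCc1cc(OCc2ccccc2)c(OCc2ccccc2)c(OC)c1 | intermediate
13 | (3R)-5-[3,4-bis(benzyloxy)-5-methoxyphenyl]-3-hydroxypentanoic acid | OC(=O)C[C@H](O)CCc1cc(OCc2ccccc2)c(OCc2ccccc2)c(OC)c1 | intermediate
14 | 1-(benzyloxy)-2-methoxy-4-vinylbenzene | C=Cc1ccc(OCc2ccccc2)c(OC)c1 | starting material
15 | (5R)-7-[3,4-bis(benzyloxy)-5-methoxyphenyl]-1-[4-(benzyloxy)-3-methoxyphenyl]-5-hydroxyheptan-3-one | COc1cc(CCC(=O)C[C@H](O)CCc2cc(OCc3ccccc3)c(OCc3ccccc3)c(OC)c2)ccc1OCc1ccccc1 | intermediate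
16 | (5R)-7-(3,4-dihydroxy-5-methoxyphenyl)-5-hydroxy-1-(4-hydroxy-3-methoxyphenyl)heptan-3-one | COc1cc(CCC(=O)C[C@H](O)CCc2cc(O)c(O)c(OC)c2)ccc1O | target

**Step count.** Total: 7 steps. Longest linear sequence: 7 steps (1 → 16); styrene 14 enters as bought.

**Steps most likely to fail**

Step 6 (key step). The electron-rich styrene may be oxidised directly by the photocatalyst and oligomerise. Reduction of the electron-rich C1 benzylic radical may be slow, so that telomerisation competes. The acyl radical may be quenched to the aldehyde before it adds. The free C5 hydroxyl may capture the phosphine radical cation.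
The fallback replaces the radical addition by a polar acyl substitution that forms the same C2–C3 bond. It sets out from 12 and 14 and returns at 15. Ester 12 is treated with Me(MeO)NH·HCl and iPrMgCl (THF, −20 °C) to give the N-methoxy-N-methylamide (Weinreb amide) F1. Styrene 14 is hydroborated with 9-BBN to the B-alkyl-9-borabicyclononane F2 (not isolated) and oxidised with H2O2/NaOH to the primary alcohol F3. An Appel reaction (CBr4, PPh3, CH2Cl2) converts F3 into the bromide F4, and Mg in THF then gives the Grignard reagent F5. Addition of F5 (3 equiv, the first deprotonating the hydroxyl) to F1 at 0 °C, then aqueous NH4Cl, should give 15 through the chelated tetrahedral intermediate.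

Step 2. Transfer reduction or decarboxylation may stall, or the alkylidene intermediate may take up a second Meldrum's acid.
The fallback separates chain extension from reduction. It sets out from 3 and returns at 7. Knoevenagel–Doebner condensation of 3 with malonic acid (pyridine, cat. piperidine, 90 °C) passes through the arylidenemalonic acid F6 (not isolated) and should give the (E)-cinnamic acid F7. Diimide generated from p-toluenesulfonyl hydrazide and NaOAc (DME/H2O, reflux) then saturates the C=C without touching the benzyl ethers and gives 7.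

Step 4. Enantiofacial control may be incomplete, or turnover may be slow if traces of imidazole or acid from step 3 poison the catalyst.
The fallback replaces metal catalysis by biocatalysis. It sets out from 11 and returns at 12. An (R)-selective ketoreductase chosen from a commercial panel (NADPH, glucose/glucose dehydrogenase recycling, phosphate buffer/DMSO, 30 °C) reduces 11 directly to 12; this fallback makes no new compound (F0).

**Further compounds**

F1 | step 6 | (3R)-5-[3,4-bis(benzyloxy)-5-methoxyphenyl]-3-hydroxy-N-methoxy-N-methylpentanamide | CON(C)C(=O)C[C@H](O)CCc1cc(OCc2ccccc2)c(OCc2ccccc2)c(OC)c1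
F2 | step 6 | 9-{2-[4-(benzyloxy)-3-methoxyphenyl]ethyl}-9-borabicyclo[3.3.1]nonane | COc1cc(CCB2C3CCCC2CCC3)ccc1OCc1ccccc1
F3 | step 6 | 2-[4-(benzyloxy)-3-methoxyphenyl]ethanol | COc1cc(CCO)ccc1OCc1ccccc1
F4 | step 6 | 1-(benzyloxy)-4-(2-bromoethyl)-2-methoxybenzene | COc1cc(CCBr)ccc1OCc1ccccc1
F5 | step 6 | {2-[4-(benzyloxy)-3-methoxyphenyl]ethyl}magnesium bromide | COc1cc(CC[Mg]Br)ccc1OCc1ccccc1
F6 | step 2 | 2-[3,4-bis(benzyloxy)-5-methoxybenzylidene]malonic acid | OC(=O)C(=Cc1cc(OCc2ccccc2)c(OCc2ccccc2)c(OC)c1)C(=O)O
F7 | step 2 | (E)-3-[3,4-bis(benzyloxy)-5-methoxyphenyl]acrylic acid | OC(=O)/C=C/c1cc(OCc2ccccc2)c(OCc2ccccc2)c(OC)c1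
F0 | step 4 | none | none
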